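**Plan**
The target 11 is 7-hydroxy-5,6,8,3',4'-pentamethoxyflavone. The retrosynthesis first opens ring C at O1–C2, giving an ortho-hydroxyaryl ynone, and then cuts both bonds to the carbonyl carbon, C4a–C4 and C4–C3.
Enabling feature: C4 is a lone carbonyl carbon between C4a of the fully substituted ring A and the C3–C2 unit, so it can come from CO. The ring A partner is a mirror-symmetric aryl iodide whose two methoxy groups ortho to iodine are equivalent, so whichever later becomes O1 gives the same flavone.
Forward: 1,2,4,5-tetramethoxybenzene is hydroxylated, benzylated and iodinated to the ring A iodide 6. Iodide 6, CO and 4-ethynyl-1,2-dimethoxybenzene are then joined in one palladium-catalysed step to the open-chain ynone 9 (ring A–C4–C3≡C2–ring B).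
BCl3 frees the 7-OH and one ortho OH, and base closes ring C last by 6-endo attack of that phenol on C2.
Stereochemistry: there is none to set, since the target has no stereocentre and no stereogenic double bond.

Key step: step 4

Remark on the chemistry: locants C2, C3, C4, C4a and O1 follow flavone (2-aryl-4H-chromen-4-one) numbering. Compounds 1, 7 and 8 are taken as purchased.

**Route**

Step 1
Reactants: 1 1,2,4,5-tetramethoxybenzene
Product: 4 2,3,5,6-tetramethoxyphenol, via (2,3,5,6-tetramethoxyphenyl)lithium 2 (not isolated), via dimethyl (2,3,5,6-tetramethoxyphenyl)boronate 3 (not isolated)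
Conditions: n-BuLi (1.1 equiv), THF, 0 °C; B(OMe)3, -78 °C to rt; AcOH, 30% H2O2, 0 °C to rt
Reagents that add atoms: hydrogen peroxide, OO (oxygen of 4); n-butyllithium, [Li]CCCC (Li of 2); trimethyl borate, COB(OC)OC (B(OMe)2 of 3)
Why: Each ring C–H of 1 lies between two methoxy groups and the two sites are equivalent, so directed ortho-lithiation should be fast and regiodefined, and borylation followed by peroxide oxidation of the C–B bond (1,2-aryl shift from boron to oxygen) should give the phenol at that carbon.

Step 2
Reactants: 4 2,3,5,6-tetramethoxyphenol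
Product: 5 1-(benzyloxy)-2,3,5,6-tetramethoxybenzene
Conditions: BnBr, K2CO3, DMF, 50 °C
Reagents that add atoms: benzyl bromide, BrCc1ccccc1
Why: This is a Williamson ether synthesis, in which the phenoxide is alkylated at oxygen by a reactive benzylic halide, and the flanking methoxy groups should only slow it.

Step 3
Reactants: 5 1-(benzyloxy)-2,3,5,6-tetramethoxybenzene
Product: 6 1-(benzyloxy)-4-iodo-2,3,5,6-tetramethoxybenzene
Conditions: N-iodosuccinimide (1.1 equiv), CF3CO2H (cat.), MeCN, 0 °C to rt, dark
Reagents that add atoms: N-iodosuccinimide, O=C1CCC(=O)N1I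
Why: Electrophilic aromatic iodination should occur at the only unsubstituted position of the pentaoxygenated ring (para to the benzyloxy group, ortho to two methoxy groups), which is far more nucleophilic than the benzyl ring.

Step 4
Reactants: 6 1-(benzyloxy)-4-iodo-2,3,5,6-tetramethoxybenzene; 7 4-ethynyl-1,2-dimethoxybenzene; 8 carbon monoxide
Product: 9 1-[4-(benzyloxy)-2,3,5,6-tetramethoxyphenyl]-3-(3,4-dimethoxyphenyl)prop-2-yn-1-one
Conditions: PdCl2(PPh3)2 (5 mol %), Et3N (3 equiv), CO (20 bar), THF, 70 °C
Reagents that add atoms: none
Why: PdCl2(PPh3)2 is reduced in the flask to zerovalent palladium, which inserts into the C–I bond of 6; CO then inserts into the aryl–palladium bond to give an aroylpalladium iodide (divalent palladium) and so forms C4a–C4. Deprotonation of the palladium-bound alkyne 7 by Et3N delivers the alkynyl group to the metal, and reductive elimination forms C4–C3 and returns zerovalent palladium. The closest known reaction type is the carbonylative Sonogashira coupling of aryl iodides, terminal alkynes and CO to alkynyl aryl ketones. No ring is closed and no stereocentre is created in this step; ring C is left for step 6. The selectivity required is carbonylative over direct alkynylation, and it should be secured by the CO pressure, the absence of a copper co-catalyst and the two methoxy groups flanking the C–Pd bond, which hinder approach of the alkyne to the arylpalladium far more than they hinder insertion of the small CO ligand. Because 6 is mirror-symmetric there is no regiochemical question, and the benzyl ether and all methoxy groups should be inert to these conditions.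

Step 5
Reactants: 9 1-[4-(benzyloxy)-2,3,5,6-tetramethoxyphenyl]-3-(3,4-dimethoxyphenyl)prop-2-yn-1-one
Product: 10 1-(2,4-dihydroxy-3,5,6-trimethoxyphenyl)-3-(3,4-dimethoxyphenyl)prop-2-yn-1-one
Conditions: BCl3 (4 equiv), pentamethylbenzene (3 equiv), CH2Cl2, -78 to -20 °C; then H2O
Reagents that add atoms: none
Why: In this Lewis-acid ether cleavage, BCl3 should remove the benzyl group (its cation trapped by pentamethylbenzene) and, by chelation between the ketone oxygen and a neighbouring methoxy oxygen, exactly one of the two equivalent ortho methyl groups as chloromethane, while the methoxy groups that lack an adjacent carbonyl should survive at low temperature.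

Step 6
Reactants: 10 1-(2,4-dihydroxy-3,5,6-trimethoxyphenyl)-3-(3,4-dimethoxyphenyl)prop-2-yn-1-one
Product: 11 2-(3,4-dimethoxyphenyl)-7-hydroxy-5,6,8-trimethoxy-4H-chromen-4-one
Conditions: K2CO3, dry acetone, reflux; then 1 M HCl
Reagents that add atoms: none
Why: Intramolecular oxa-Michael addition of the ortho phenoxide to the β-carbon of the ynone (6-endo-dig) passes through a stabilised allenolate and should therefore be preferred over 5-exo closure in a dry aprotic medium, and protonation then gives the chromen-4-one.

**Compound list**
1 | 1,2,4,5-tetramethoxybenzene | COc1cc(OC)c(OC)cc1OC | starting material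
2 | (2,3,5,6-tetramethoxyphenyl)lithium | [Li]c1c(OC)c(OC)cc(OC)c1OC | intermediate
3 | dimethyl (2,3,5,6-tetramethoxyphenyl)boronate | COB(OC)c1c(OC)c(OC)cc(OC)c1OC | intermediate
4 | 2,3,5,6-tetramethoxyphenol | COc1cc(OC)c(OC)c(O)c1OC | intermediate
5 | 1-(benzyloxy)-2,3,5,6-tetramethoxybenzene | COc1cc(OC)c(OC)c(OCc2ccccc2)c1OC | intermediate
6 | 1-(benzyloxy)-4-iodo-2,3,5,6-tetramethoxybenzene | COc1c(OC)c(I)c(OC)c(OC)c1OCc1ccccc1 | intermediate
7 | 4-ethynyl-1,2-dimethoxybenzene | COc1ccc(C#C)cc1OC | starting material
8 | carbon monoxide | [C-]#[O+] | starting material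
9 | 1-[4-(benzyloxy)-2,3,5,6-tetramethoxyphenyl]-3-(3,4-dimethoxyphenyl)prop-2-yn-1-one | COc1ccc(C#CC(=O)c2c(OC)c(OC)c(OCc3ccccc3)c(OC)c2OC)cc1OC | intermediate
10 | 1-(2,4-dihydroxy-3,5,6-trimethoxyphenyl)-3-(3,4-dimethoxyphenyl)prop-2-yn-1-one | COc1ccc(C#CC(=O)c2c(O)c(OC)c(O)c(OC)c2OC)cc1OC | intermediate
11 | 2-(3,4-dimethoxyphenyl)-7-hydroxy-5,6,8-trimethoxy-4H-chromen-4-one | COc1ccc(-c2cc(=O)c3c(OC)c(OC)c(O)c(OC)c3o2)cc1OC | target

**Count**
Total steps: 6. Longest linear sequence: 6 steps (1 → 4 → 5 → 6 → 9 → 10 → 11).

**Steps most likely to fail and fallbacks**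

Step 4 (three-component coupling). What may go wrong: slow oxidative addition at the crowded, electron-rich C–I bond, competing direct alkynylation without CO uptake, or reductive loss of iodine.
The fallback sets out from 6 (with 7) and comes back at 9. Iodine–magnesium exchange on 6 with i-PrMgCl·LiCl in THF at 0 °C would give [4-(benzyloxy)-2,3,5,6-tetramethoxyphenyl]magnesium chloride F1, and quenching with DMF would give 4-(benzyloxy)-2,3,5,6-tetramethoxybenzaldehyde F2. Alkyne 7 would be deprotonated with n-BuLi in THF at -78 °C to [(3,4-dimethoxyphenyl)ethynyl]lithium F3, which should add to F2 to give racemic 1-[4-(benzyloxy)-2,3,5,6-tetramethoxyphenyl]-3-(3,4-dimethoxyphenyl)prop-2-yn-1-ol F4. Oxidation of this propargylic alcohol with MnO2 in CH2Cl2 would deliver ynone 9. The same two bonds to C4 are formed, with the carbonyl carbon drawn from DMF instead of CO.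

Step 5 (BCl3 deprotection). What may go wrong: loss of a second methyl group (the other ortho methoxy or a flanked one), or addition of chloride or HCl across the Lewis-acid-activated triple bond.
The fallback sets out from 9 and comes back at 11, bypassing 10. Treating 9 with ICl in CH2Cl2 at -78 °C should trigger iodocyclisation. One ortho methoxy oxygen attacks the iodine-activated alkyne in the 6-endo mode and chloride removes its methyl group, giving 7-(benzyloxy)-2-(3,4-dimethoxyphenyl)-3-iodo-5,6,8-trimethoxy-4H-chromen-4-one F5. Hydrogenolysis (H2, Pd/C as 10% palladium on carbon, Et3N, EtOAc/MeOH, rt) would then remove both the C3 iodine and the benzyl group to give 11. No free ortho phenol and no selective Lewis-acid demethylation are needed.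

Step 6 (ring C closure). What may go wrong: competing 5-exo-dig closure to the benzofuranone (aurone-type) isomer, or sluggish addition because the para phenoxide lowers the electrophilicity of the ynone.
The fallback sets out from 10 and comes back at 11. Diethylamine in EtOH at rt should add to the ynone to give the enaminone (E)-3-(diethylamino)-1-(2,4-dihydroxy-3,5,6-trimethoxyphenyl)-3-(3,4-dimethoxyphenyl)prop-2-en-1-one F6. On warming, the ortho phenol should displace the amine at the β-carbon by intramolecular addition–elimination, which can only give the six-membered ring, so 11 is formed with loss of diethylamine.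

**Further compounds**
F1 | step 4 | [4-(benzyloxy)-2,3,5,6-tetramethoxyphenyl]magnesium chloride | COc1c(OC)c([Mg]Cl)c(OC)c(OC)c1OCc1ccccc1
F2 | step 4 | 4-(benzyloxy)-2,3,5,6-tetramethoxybenzaldehyde | COc1c(OC)c(C=O)c(OC)c(OC)c1OCc1ccccc1
F3 | step 4 | [(3,4-dimethoxyphenyl)ethynyl]lithium | [Li]C#Cc1ccc(OC)c(OC)c1
F4 | step 4 | 1-[4-(benzyloxy)-2,3,5,6-tetramethoxyphenyl]-3-(3,4-dimethoxyphenyl)prop-2-yn-1-ol (racemic) | COc1ccc(C#CC(O)c2c(OC)c(OC)c(OCc3ccccc3)c(OC)c2OC)cc1OC
F5 | step 5 | 7-(benzyloxy)-2-(3,4-dimethoxyphenyl)-3-iodo-5,6,8-trimethoxy-4H-chromen-4-one | COc1ccc(-c2oc3c(OC)c(OCc4ccccc4)c(OC)c(OC)c3c(=O)c2I)cc1OC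
F6 | step 6 | (E)-3-(diethylamino)-1-(2,4-dihydroxy-3,5,6-trimethoxyphenyl)-3-(3,4-dimethoxyphenyl)prop-2-en-1-one | CCN(CC)/C(=C/C(=O)c1c(O)c(OC)c(O)c(OC)c1OC)c1ccc(OC)c(OC)c1
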